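The depside is cut at the aryl ester C–O bond and, in the same stroke, ring A is opened between C1 and C6. The ester carbonyl carbon, the six ring A carbons and the propyl group form one linear C10 chain, a 3,5,7-trioxodecanoate, whose C3 and C5 oxygens become those on ring carbons C2 and C4 and whose C7 becomes the propyl-bearing C6. Heating a diketo-dioxinone with the ring B phenol forms the ester by acylketene capture, then base closes ring A by C2–C7 aldol aromatization in the same flask. The precursors are 6-(2,4-dioxoheptyl)-2,2-dimethyl-1,3-dioxin-4-one and benzyl 2-benzyloxy-4-hydroxy-6-propylbenzoate, itself made from the same dioxinone.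

Key step: step 8

Assumption: the target has no stereocenters, and chlorotriisopropylsilane, iodomethane, n-Bu4NF and the bases used are taken as commercial reagents.

Step 1
Reactants: 1 2,2,6-trimethyl-4H-1,3-dioxin-4-one; 2 acetyl chloride
Product: 3 2,2-dimethyl-6-(2-oxopropyl)-4H-1,3-dioxin-4-one
Conditions: LiN(SiMe3)2 (2 equiv), 1 (2 equiv), THF, −78 °C; then 2 (1 equiv), −78 °C; aq. HCl quench
Reagents that add atoms: none
Why: The lithium dienolate of 1 is acylated at its terminal (C6 methyl) carbon in a vinylogous Claisen-type C-acylation, and the second equivalent of enolate absorbs the proton of the more acidic product so that the conversion of 2 should be complete.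

Step 2
Reactants: 3 2,2-dimethyl-6-(2-oxopropyl)-4H-1,3-dioxin-4-one; 4 N-methoxy-N-methylbutanamide
Product: 5 6-(2,4-dioxoheptyl)-2,2-dimethyl-4H-1,3-dioxin-4-one
Conditions: LiN(i-Pr)2 (3 equiv), THF, −78 °C; then 4, −78 to −20 °C; aq. HCl quench (pH 3)
Reagents that add atoms: none
Why: Double deprotonation of 3 gives a dianion whose terminal, methyl-derived carbanion is the more nucleophilic site and attacks the N-methoxy-N-methylamide, the chelated tetrahedral adduct preventing over-addition (Claisen-type acylation of a dicarbonyl dianion).

Step 3
Reactants: 5 6-(2,4-dioxoheptyl)-2,2-dimethyl-4H-1,3-dioxin-4-one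
Product: 6 7-hydroxy-2,2-dimethyl-5-propyl-4H-1,3-benzodioxin-4-one
Conditions: Et3N (2 equiv), CH2Cl2, rt; 1 M aq. HCl wash
Reagents that add atoms: none
Why: The amine enolizes the methylene between the dioxinone ring and the neighbouring ketone, the dienolate adds through the dioxinone C5 carbon to the propyl ketone in a six-membered intramolecular aldol closure, and loss of water with enolization of the remaining ketone should give the arene with the dioxinone kept as the acetonide of the salicylate (biomimetic polyketide aldol aromatization), the dioxinone ring staying intact at room temperature.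

Step 4
Reactants: 6 7-hydroxy-2,2-dimethyl-5-propyl-4H-1,3-benzodioxin-4-one; 7 benzyl alcohol
Product: 8 benzyl 2,4-dihydroxy-6-propylbenzoate
Conditions: NaH (3 equiv), 7 (5 equiv), THF, 0 to 60 °C; 1 M aq. HCl quench
Reagents that add atoms: none
Why: Sodium benzyloxide adds to the lactone-type carbonyl of the benzodioxinone and the ring opens with release of acetone (alkoxide transesterification of a salicylate acetonide), with excess alkoxide and gentle heating chosen because the C7 phenoxide lowers the electrophilicity of that carbonyl.

Step 5
Reactants: 8 benzyl 2,4-dihydroxy-6-propylbenzoate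
Product: 9 benzyl 2-hydroxy-6-propyl-4-(triisopropylsilyloxy)benzoate
Conditions: i-Pr3SiCl (1.05 equiv), imidazole, DMF, 0 °C to rt
Reagents that add atoms: chlorotriisopropylsilane, CC(C)[Si](Cl)(C(C)C)C(C)C
Why: The C4 hydroxyl is the more acidic and unencumbered phenol while the C2 hydroxyl is held in a hydrogen bond to the ester carbonyl, so the bulky silyl chloride should react only at C4 (selective O-silylation).

Step 6
Reactants: 9 benzyl 2-hydroxy-6-propyl-4-(triisopropylsilyloxy)benzoate; 10 benzyl bromide
Product: 11 benzyl 2-(benzyloxy)-6-propyl-4-(triisopropylsilyloxy)benzoate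
Conditions: K2CO3, acetone, 56 °C
Reagents that add atoms: none
Why: Williamson etherification of the remaining hydrogen-bonded phenol, with the triisopropylsilyl ether chosen because it should resist carbonate in acetone, so that no silyl loss and no benzylation at the C4 oxygen is expected.

Step 7
Reactants: 11 benzyl 2-(benzyloxy)-6-propyl-4-(triisopropylsilyloxy)benzoate
Product: 12 benzyl 2-(benzyloxy)-4-hydroxy-6-propylbenzoate
Conditions: n-Bu4NF, AcOH, THF, 0 °C
Reagents that add atoms: none
Why: Fluoride-induced cleavage of the aryl silyl ether, buffered with acetic acid so that the liberated phenoxide is protonated at once and the benzyl ester and ether stay untouched.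

Step 8
Reactants: 5 6-(2,4-dioxoheptyl)-2,2-dimethyl-4H-1,3-dioxin-4-one; 12 benzyl 2-(benzyloxy)-4-hydroxy-6-propylbenzoate
Product: 15 3-(benzyloxy)-4-(benzyloxycarbonyl)-5-propylphenyl 2,4-dihydroxy-6-propylbenzoate, via acylketene 13 (not isolated), via aryl triketo ester 14 (not isolated)
Conditions: 5 (1.5–2 equiv, added in portions), toluene, 110 °C; cool; then Et3N, CH2Cl2, 0 °C to rt; 1 M aq. HCl wash
Reagents that add atoms: none
Why: At 110 °C dioxinone 5 loses acetone by retro-hetero-Diels–Alder reaction to give acylketene 13, whose ketene carbon is attacked by the only free hydroxyl of 12 (the ring B C4 phenol) to give aryl 3,5,7-trioxodecanoate 14; this joins the established thermal acylation of phenols by dioxinone-derived acylketenes to the biomimetic aldol aromatization of 3,5,7-triketo esters. With Et3N the doubly activated C2 methylene enolizes and adds to the C7 ketone in a 6-exo-trig aldol closure (6-enolexo as counted from the C1–C2 ester enolate), forming the C2–C7 bond of the one carbocycle closed in this step; loss of water and enolization of the C3 and C5 carbonyls should then give aromatic ring A with hydroxyls at C2 and C4 and propyl at C6. No stereocenter is formed. The step needs O-acylation at a single site, which is secured because the ring B C2 oxygen and the carboxyl are benzylated, and it needs C2-to-C7 aldol closure in preference to lactonization of the C5 enol to a 4-hydroxy-2-pyranone or C6-to-C1 Claisen closure, both of which would expel the phenol. The high acidity of C2 and an amine base in an aprotic solvent favour the aldol path and leave no external nucleophile to intercept a reversibly re-formed acylketene, while the chain length alone fixes the substitution pattern of ring A. Excess 5 added in portions should compensate for acylketene lost to self-cyclization, and the hindered 2,6-disubstituted benzoate is never made by acylation because ring A is built after the ester bond exists.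

Step 9
Reactants: 15 3-(benzyloxy)-4-(benzyloxycarbonyl)-5-propylphenyl 2,4-dihydroxy-6-propylbenzoate
Product: 16 3-(benzyloxy)-4-(benzyloxycarbonyl)-5-propylphenyl 2,4-dimethoxy-6-propylbenzoate
Conditions: MeI (excess), K2CO3, acetone, 56 °C
Reagents that add atoms: iodomethane, CI
Why: Williamson O-methylation of both ring A phenols, the free C4 hydroxyl reacting first and the hydrogen-bonded C2 hydroxyl following on heating, while ring B carries no free hydroxyl.

Step 10
Reactants: 16 3-(benzyloxy)-4-(benzyloxycarbonyl)-5-propylphenyl 2,4-dimethoxy-6-propylbenzoate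
Product: 17 4-[(2,4-dimethoxy-6-propylbenzoyl)oxy]-2-hydroxy-6-propylbenzoic acid
Conditions: H2 (1 atm), Pd/C (10 wt%), EtOAc, rt
Reagents that add atoms: none
Why: Catalytic hydrogenolysis cleaves the benzylic C–O bonds of the benzyl ether and the benzyl ester, while the aryl methyl ethers, the aryl ester and the arenes should be inert under these conditions.

Compound list
1 | 2,2,6-trimethyl-4H-1,3-dioxin-4-one | CC1=CC(=O)OC(C)(C)O1 | starting material
2 | acetyl chloride | CC(Cl)=O | starting material
3 | 2,2-dimethyl-6-(2-oxopropyl)-4H-1,3-dioxin-4-one | CC(=O)CC1=CC(=O)OC(C)(C)O1 | intermediate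
4 | N-methoxy-N-methylbutanamide | CCCC(=O)N(C)OC | starting material
5 | 6-(2,4-dioxoheptyl)-2,2-dimethyl-4H-1,3-dioxin-4-one | CCCC(=O)CC(=O)CC1=CC(=O)OC(C)(C)O1 | intermediate
6 | 7-hydroxy-2,2-dimethyl-5-propyl-4H-1,3-benzodioxin-4-one | CCCc1cc(O)cc2OC(C)(C)OC(=O)c12 | intermediate
7 | benzyl alcohol | OCc1ccccc1 | starting material
8 | benzyl 2,4-dihydroxy-6-propylbenzoate | CCCc1cc(O)cc(O)c1C(=O)OCc1ccccc1 | intermediate
9 | benzyl 2-hydroxy-6-propyl-4-(triisopropylsilyloxy)benzoate | CCCc1cc(O[Si](C(C)C)(C(C)C)C(C)C)cc(O)c1C(=O)OCc1ccccc1 | intermediate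
10 | benzyl bromide | BrCc1ccccc1 | starting material
11 | benzyl 2-(benzyloxy)-6-propyl-4-(triisopropylsilyloxy)benzoate | CCCc1cc(O[Si](C(C)C)(C(C)C)C(C)C)cc(OCc2ccccc2)c1C(=O)OCc1ccccc1 | intermediate
12 | benzyl 2-(benzyloxy)-4-hydroxy-6-propylbenzoate | CCCc1cc(O)cc(OCc2ccccc2)c1C(=O)OCc1ccccc1 | intermediate
13 | 3,5,7-trioxodec-1-en-1-one (acylketene) | CCCC(=O)CC(=O)CC(=O)C=C=O | intermediate
14 | 3-(benzyloxy)-4-(benzyloxycarbonyl)-5-propylphenyl 3,5,7-trioxodecanoate | CCCC(=O)CC(=O)CC(=O)CC(=O)Oc1cc(CCC)c(C(=O)OCc2ccccc2)c(OCc2ccccc2)c1 | intermediate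
15 | 3-(benzyloxy)-4-(benzyloxycarbonyl)-5-propylphenyl 2,4-dihydroxy-6-propylbenzoate | CCCc1cc(O)cc(O)c1C(=O)Oc1cc(CCC)c(C(=O)OCc2ccccc2)c(OCc2ccccc2)c1 | intermediate
16 | 3-(benzyloxy)-4-(benzyloxycarbonyl)-5-propylphenyl 2,4-dimethoxy-6-propylbenzoate | CCCc1cc(OC)cc(OC)c1C(=O)Oc1cc(CCC)c(C(=O)OCc2ccccc2)c(OCc2ccccc2)c1 | intermediate
17 | 4-[(2,4-dimethoxy-6-propylbenzoyl)oxy]-2-hydroxy-6-propylbenzoic acid | CCCc1cc(OC(=O)c2c(CCC)cc(OC)cc2OC)cc(O)c1C(=O)O | target

Total step count: 10 steps.
Longest linear sequence: 10 steps (steps 1 to 10, through compounds 3, 5, 6, 8, 9, 11, 12, 15, 16 and 17). Compound 5 is also the second reactant of step 8, so no separate branch adds steps.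

Steps most likely to fail

Step 8. The acylketene may be consumed by capture of its own C5 enol (pyranone formation) or by dimerization before the weakly nucleophilic phenol adds. After capture, the aryl ester may be lost by lactonization, by Claisen-type closure that expels the phenoxide, or by elimination back to the acylketene. The fallback makes the ester from a preformed ring A acid. It sets out from compound 8: double O-methylation (MeI, K2CO3, acetone, 56 °C) should give benzyl 2,4-dimethoxy-6-propylbenzoate F1, and hydrogenolysis (H2, Pd/C, EtOAc) should give 2,4-dimethoxy-6-propylbenzoic acid F2. Condensation of F2 with phenol 12 through the mixed trifluoroacetic anhydride ((CF3CO)2O, toluene, rt), a standard esterification for hindered 2,6-disubstituted benzoic acids with phenols, comes back to the route at compound 16.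

Step 4. Once the C7 hydroxyl is deprotonated, addition of benzyloxide to the deactivated carbonyl may stall, and forcing the reaction may degrade the electron-rich resorcylate. The fallback opens the dioxinone thermally before the arene exists, so it replaces steps 3 and 4. It sets out from compound 5: heating with benzyl alcohol in toluene at 110 °C expels acetone, and the alcohol traps acylketene 13 to give benzyl 3,5,7-trioxodecanoate F3. Aldol closure with K2CO3 in i-PrOH/CH2Cl2 at rt followed by dehydration with HCl in MeOH comes back to the route at compound 8.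

Step 2. The second deprotonation may be incomplete, the more acidic product may quench unreacted dianion by proton transfer, and O-acylation or decomposition of the sensitive diketo-dioxinone may erode the material. The fallback builds the same chain by a malonate-type acylation and decarboxylation. It sets out from compound 1: the lithium dienolate (LiN(SiMe3)2, THF, −78 °C) is acylated with allyl 3-chloro-3-oxopropanoate to give allyl 4-(2,2-dimethyl-4-oxo-4H-1,3-dioxin-6-yl)-3-oxobutanoate F4. Magnesium-mediated C-acylation of its activated methylene (MgCl2, pyridine, butanoyl chloride, CH2Cl2, 0 °C) gives allyl 2-[(2,2-dimethyl-4-oxo-4H-1,3-dioxin-6-yl)acetyl]-3-oxohexanoate F5. Deallylation with Pd(PPh3)4 (zerovalent palladium) and morpholine in THF, followed by spontaneous decarboxylation, comes back to the route at compound 5.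

Further compounds
F1 | step 8 | benzyl 2,4-dimethoxy-6-propylbenzoate | CCCc1cc(OC)cc(OC)c1C(=O)OCc1ccccc1
F2 | step 8 | 2,4-dimethoxy-6-propylbenzoic acid | CCCc1cc(OC)cc(OC)c1C(=O)O
F3 | step 4 | benzyl 3,5,7-trioxodecanoate | CCCC(=O)CC(=O)CC(=O)CC(=O)OCc1ccccc1
F4 | step 2 | allyl 4-(2,2-dimethyl-4-oxo-4H-1,3-dioxin-6-yl)-3-oxobutanoate | C=CCOC(=O)CC(=O)CC1=CC(=O)OC(C)(C)O1
F5 | step 2 | allyl 2-[(2,2-dimethyl-4-oxo-4H-1,3-dioxin-6-yl)acetyl]-3-oxohexanoate | CCCC(=O)C(C(=O)OCC=C)C(=O)CC1=CC(=O)OC(C)(C)O1
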